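The earlier runs and the new flask stem from a simulated flask with constants of no real substance; the scatter is artificial.

The readings of Friday's flask could not reach the asked time, since they stop at 8.00 h and the question stands at 15 h, so I had to put a mean rate in place of the missing curve.

in all of them: substrate 0.050 M

| run | catalyst | remark | time |
|---|---|---|---|
| Friday's | 3.4 mM | the very flask that is asked about, followed so far |  |
| Wednesday's | 2.3 mM | run made earlier |  |
| flask | 3.4 mM |  | 15 h |

| run | time / h | target / % | isomer of the product / % |
|---|---|---|---|
| Friday's | 0.417 | 10.5 | 0.7 |
| Friday's | 1.00 | 20.8 | 1.7 |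
| Friday's | 2.00 | 30.1 | 2.7 |
| Friday's | 3.00 | 34.3 | 3.7 |
| Friday's | 5.00 | 36.0 | 6.6 |
| Friday's | 6.00 | 36.2 | 8.0 |
| Friday's | 8.00 | 36.3 | 10.1 |
| Wednesday's | 0.500 | 11.8 | 0.2 |
| Wednesday's | 0.667 | 15.6 | 1.2 |
| Wednesday's | 1.00 | 20.6 | 0.7 |
| Wednesday's | 1.50 | 26.8 | 0.9 |
| Wednesday's | 2.50 | 33.2 | 1.9 |
| Wednesday's | 4.00 | 37.0 | 4.0 |
| Wednesday's | 6.00 | 37.5 | 5.4 |

(each reading ± 0.3 percentage points)

* ratio of target to isomer of the product at 4.0 min
* ratio of target to isomer of the product at 15 h
* which of target and isomer of the product there is more of at 15 h



I went through the runs in slow motion. At first c(target) rose quickly and kept the same pace at both loadings: at 1.00 h Friday's flask held 20.8% and Wednesday's 20.6%. The isomer of the product, at 0.2% in Wednesday's first reading, lay within the scatter, so I offered no number for 4.0 min. In the middle, c(target) in Friday's flask levelled off, reading 36.0% at 5.00 h and 36.3% at 8.00 h. Over those same hours the isomer climbed from 6.6% to 10.1%, and this climb was what would matter later.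

I divided its mean rate by the catalyst charged and got 3.43 L mol⁻¹ h⁻¹. This is the drift per catalyst, the fraction of the charge turned into isomer per hour and per unit of catalyst. I then checked the error of using a mean. Drift times catalyst times time gave 9.33% for Friday's last reading, which was 10.1%, and 4.74% for Wednesday's, which was 5.4%. Both were low, Friday's by 0.77 percentage points and Wednesday's by 0.66 points, and I accepted an error of that size. Friday's comparison used a reading the drift was made from, so Wednesday's was the real test.

For 15 h in Friday's flask the drift gave 17.5% of isomer. Target held 40.4% of what was not isomer at the last reading. Keeping that share gave 33.3% of target and a ratio of 1.90.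

The forecast gave 17 at 4.0 min (range 12 to 24), 1.95 at 15 h (range 1.65 to 2.3), and target in the lead, saying of the isomer: “It tracks the integral of substrate, not of target, because it forms fastest early on.”

Friday's flask gave a ratio of 26.5 at 4.0 min, above the forecast's range, and 2.05 at 15 h, inside it, with target ahead at 33.6% against 16.4%.

    isomer of the product + catalyst ⇌ substrate + catalyst, rate k1*[catalyst]*[isomer of the product] forward; the back reaction follows from the equilibrium constant (k = 4.30 L mol⁻¹ h⁻¹)
    substrate ⇌ target (K = 0.680, k = 0.300 h⁻¹)
    target + catalyst ⇌ isomer of the product + catalyst, rate k3*[catalyst]*[target] forward; the back reaction follows from the equilibrium constant (K = 1.10, k = 7.00 L mol⁻¹ h⁻¹)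

The forecast and Friday's flask parted in the first minutes and agreed at 15 h. In Friday's flask, the step between substrate and target, taken by itself with both directions together, had a relaxation half-life of 0.935 h, short against 15 h. At 15.0 h target was being made at 0.341 of the rate at which it was used up, each step taken net. In the neighbour with 0.0020 M of catalyst, the drift gives 10.3% of isomer at 15 h and a ratio of 3.52; the computed flask holds 11.1%, with a ratio of 3.22.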